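**Retrosynthetic overview**
- The depside ester C(=O)–O bond is cut last into a ring A acid (2-benzyloxy-4-methoxy) and a ring B phenol (benzyl ester), both with the side-chain ketones masked as dioxolanes; the benzyl groups come off in the final step.
- Both halves come from one resorcylate, methyl 2,4-dihydroxy-6-[(2-pentyl-1,3-dioxolan-2-yl)methyl]benzoate, by differentiating its phenols (the 4-OH alkylates first, the chelated 2-OH second).
- The 2-oxoheptyl chain is cut at C2–C3: pentyl Grignard on the Weinreb amide of a homophthalate half-acid.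
- The homophthalate is cut at two bonds at once, aryl–CH2 and aryl–CO2Me, by insertion of 3,5-bis(benzyloxy)benzyne into dimethyl malonate. The feature that allows this: in ring A and in ring B the carboxyl carbon (on C1) and the benzylic CH2 of the 2-oxoheptyl chain (on C6) sit on neighbouring ring carbons, the other neighbour of C1 (C2) carries oxygen, and C4 carries the second oxygen.
- No carbocycle is built: both benzene rings come from 3,5-bis(benzyloxy)phenol, and the only rings formed are two temporary dioxolanes.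

Key step: step 4

Remark: the target has no stereocentre; ring A is the 2-hydroxy-4-methoxybenzoyl ring and ring B the benzoic acid ring; 3,5-bis(benzyloxy)phenol is taken as purchasable.

**Route**

Step 1
Reactants: 1 3,5-bis(benzyloxy)phenol
Product: 2 3,5-bis(benzyloxy)phenyl isopropylcarbamate
Conditions: iPrNCO, Et3N (cat.), CH2Cl2, rt
Reagents that add atoms: isopropyl isocyanate, CC(C)N=C=O
Why: Amine-catalysed addition of the phenol to the isocyanate (carbamoylation) should give an N-monoalkyl carbamate that is a strong ortho-directing group and can later be removed under mild base.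

Step 2
Reactants: 2 3,5-bis(benzyloxy)phenyl isopropylcarbamate
Product: 6 3,5-bis(benzyloxy)-2-(trimethylsilyl)phenyl isopropylcarbamate, via N-TBS carbamate 3 (not isolated), via aryllithium 4 (not isolated), via N-TBS C-TMS carbamate 5 (not isolated)
Conditions: TBSOTf, TMEDA, Et2O, 0 °C to rt; n-BuLi, TMEDA, −78 °C; Me3SiCl, −78 °C to rt; aq. NaHSO4
Reagents that add atoms: chlorotrimethylsilane, C[Si](C)(C)Cl
Why: Directed ortho-metalation: N-silylation masks the N–H, the carbamate then steers n-BuLi to C2 (equivalent to C6), where the neighbouring benzyloxy oxygen cooperates, whereas C4 between the two ethers lacks the carbamate; Me3SiCl traps the aryllithium at −78 °C before any anionic Fries shift, and the aqueous work-up removes the N-silyl group.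

Step 3
Reactants: 6 3,5-bis(benzyloxy)-2-(trimethylsilyl)phenyl isopropylcarbamate
Product: 8 3,5-bis(benzyloxy)-2-(trimethylsilyl)phenyl trifluoromethanesulfonate, via silylphenol 7 (not isolated)
Conditions: DBU, Et2NH, MeCN, 40 °C; then PhNTf2, rt
Reagents that add atoms: N-phenylbis(trifluoromethanesulfonimide), O=S(=O)(N(c1ccccc1)S(=O)(=O)C(F)(F)F)C(F)(F)F
Why: E1cB cleavage of the N-monoalkyl carbamate by DBU should expel isopropyl isocyanate, which Et2NH scavenges as a urea, and the resulting phenoxide is triflated in the same flask by the mild triflyl donor without touching the C–Si bond (phenol triflation).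

Step 4
Reactants: 8 3,5-bis(benzyloxy)-2-(trimethylsilyl)phenyl trifluoromethanesulfonate, 9 dimethyl malonate
Product: 11 methyl 2,4-bis(benzyloxy)-6-(2-methoxy-2-oxoethyl)benzoate, via aryne 10 (not isolated)
Conditions: CsF, 9 (2 equiv), MeCN, 80 °C
Reagents that add atoms: none
Why: Fluoride attack on silicon with loss of triflate should unveil aryne 10 (triple bond C1–C2, benzyloxy on C3); the caesium enolate of 9 adds at C1, the C2 aryl anion so formed closes onto a malonate ester carbonyl through a transient four-membered alkoxide (4-exo-trig) that fragments, so that the methoxycarbonyl group ends on C2 and the CH2CO2Me arm on C1, a net insertion of the aryne into a C–C sigma bond of the malonate. The closest known reaction type is the fluoride-mediated acyl-alkylation (sigma-bond insertion) of ortho-silylaryl triflates with malonates and beta-keto esters. No ring persists in the product and no stereocentre is formed. The step needs regioselective addition to the unsymmetrical aryne, and the C3 oxygen should secure it: it is inductively withdrawing and distorts the aryne so that C1 is the more linear, more electrophilic terminus while the developing negative charge sits at C2 next to oxygen. Acyl transfer should outrun protonation of the aryl anion because the ester carbonyl is held close by and the medium is aprotic, and the excess of 9 should limit a second arylation.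

Step 5
Reactants: 11 methyl 2,4-bis(benzyloxy)-6-(2-methoxy-2-oxoethyl)benzoate
Product: 12 2-[3,5-bis(benzyloxy)-2-(methoxycarbonyl)phenyl]acetic acid
Conditions: LiOH·H2O (1.2 equiv), THF–H2O, 0 °C to rt; then 1 M HCl
Reagents that add atoms: lithium hydroxide, [Li+].[OH-]
Why: Chemoselective saponification: the arylacetic methyl ester is unhindered, whereas the benzoate is flanked by two ortho substituents and should be inert to LiOH at room temperature.

Step 6
Reactants: 12 2-[3,5-bis(benzyloxy)-2-(methoxycarbonyl)phenyl]acetic acid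
Product: 13 methyl 2,4-bis(benzyloxy)-6-{2-[methoxy(methyl)amino]-2-oxoethyl}benzoate
Conditions: MeNHOMe·HCl, EDC·HCl, HOBt (cat.), iPr2NEt, CH2Cl2, rt
Reagents that add atoms: N,O-dimethylhydroxylamine hydrochloride, CNOC.Cl
Why: Carbodiimide amide coupling through the HOBt active ester should give the Weinreb amide while the hindered benzoate stays untouched.

Step 7
Reactants: 13 methyl 2,4-bis(benzyloxy)-6-{2-[methoxy(methyl)amino]-2-oxoethyl}benzoate, 14 pentylmagnesium bromide
Product: 16 methyl 2,4-bis(benzyloxy)-6-(2-oxoheptyl)benzoate, via magnesium hemiaminal chelate 15 (not isolated)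
Conditions: C5H11MgBr (2.2 equiv), THF, −20 to 0 °C; aq. NH4Cl
Reagents that add atoms: none
Why: Weinreb ketone synthesis: the Grignard reagent adds once, the five-membered magnesium chelate holds until the aqueous quench, and the di-ortho-substituted methyl benzoate is too hindered to react at 0 °C.

Step 8
Reactants: 16 methyl 2,4-bis(benzyloxy)-6-(2-oxoheptyl)benzoate
Product: 17 methyl 2,4-bis(benzyloxy)-6-[(2-pentyl-1,3-dioxolan-2-yl)methyl]benzoate
Conditions: TMSOCH2CH2OTMS, TMSOTf (cat.), CH2Cl2, −78 to −20 °C; pyridine quench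
Reagents that add atoms: 1,2-bis(trimethylsilyloxy)ethane, C[Si](C)(C)OCCO[Si](C)(C)C
Why: Silyl-triflate-catalysed ketalisation, driven by formation of hexamethyldisiloxane under aprotic low-temperature conditions, should avoid acid-induced enol lactonisation onto the neighbouring ester; the dioxolane then shields the ketone from enolate alkylation and from attack on the activated carboxyl group in later steps.

Step 9
Reactants: 17 methyl 2,4-bis(benzyloxy)-6-[(2-pentyl-1,3-dioxolan-2-yl)methyl]benzoate
Product: 18 methyl 2,4-dihydroxy-6-[(2-pentyl-1,3-dioxolan-2-yl)methyl]benzoate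
Conditions: H2 (1 atm), Pd/C, EtOAc, rt
Reagents that add atoms: none
Why: Hydrogenolysis of the two aryl benzyl ethers under neutral conditions should leave the dioxolane and the methyl ester intact.

Step 10
Reactants: 18 methyl 2,4-dihydroxy-6-[(2-pentyl-1,3-dioxolan-2-yl)methyl]benzoate
Product: 19 methyl 2-hydroxy-4-methoxy-6-[(2-pentyl-1,3-dioxolan-2-yl)methyl]benzoate
Conditions: MeI (1.1 equiv), K2CO3, acetone, rt
Reagents that add atoms: iodomethane, CI
Why: Regioselective Williamson ether synthesis: the 4-OH is the more acidic and unencumbered phenol, whereas the 2-OH is locked in a hydrogen bond to the ester carbonyl, so one equivalent of MeI should methylate O4 only.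

Step 11
Reactants: 19 methyl 2-hydroxy-4-methoxy-6-[(2-pentyl-1,3-dioxolan-2-yl)methyl]benzoate
Product: 20 methyl 2-(benzyloxy)-4-methoxy-6-[(2-pentyl-1,3-dioxolan-2-yl)methyl]benzoate
Conditions: BnBr, K2CO3, DMF, 60 °C
Reagents that add atoms: benzyl bromide, BrCc1ccccc1
Why: Williamson benzylation of the chelated 2-OH under more forcing conditions; the masked ketone offers no competing carbon nucleophile.

Step 12
Reactants: 20 methyl 2-(benzyloxy)-4-methoxy-6-[(2-pentyl-1,3-dioxolan-2-yl)methyl]benzoate
Product: 21 2-(benzyloxy)-4-methoxy-6-[(2-pentyl-1,3-dioxolan-2-yl)methyl]benzoic acid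
Conditions: KOH, DMSO–H2O, 90 °C; then cold aq. KHSO4 to pH 4
Reagents that add atoms: potassium hydroxide, [K+].[OH-]
Why: Saponification of the di-ortho-substituted benzoate needs hot KOH in aqueous DMSO, which the ethers and the dioxolane tolerate, and a brief cold acidification should free the acid without hydrolysing the ketal.

Step 13
Reactants: 18 methyl 2,4-dihydroxy-6-[(2-pentyl-1,3-dioxolan-2-yl)methyl]benzoate
Product: 22 methyl 4-(allyloxy)-2-hydroxy-6-[(2-pentyl-1,3-dioxolan-2-yl)methyl]benzoate
Conditions: allyl bromide (1.05 equiv), K2CO3, acetone, rt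
Reagents that add atoms: allyl bromide, C=CCBr
Why: Regioselective Williamson ether synthesis at the non-chelated 4-OH, as in step 10; allyl is chosen because it can later be removed beside a benzyl ester.

Step 14
Reactants: 22 methyl 4-(allyloxy)-2-hydroxy-6-[(2-pentyl-1,3-dioxolan-2-yl)methyl]benzoate
Product: 23 methyl 4-(allyloxy)-2-methoxy-6-[(2-pentyl-1,3-dioxolan-2-yl)methyl]benzoate
Conditions: MeI, K2CO3, DMF, 50 °C
Reagents that add atoms: iodomethane, CI
Why: Williamson methylation of the remaining chelated 2-OH with excess MeI in DMF should complete the ring B oxygenation pattern.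

Step 15
Reactants: 23 methyl 4-(allyloxy)-2-methoxy-6-[(2-pentyl-1,3-dioxolan-2-yl)methyl]benzoate
Product: 24 4-(allyloxy)-2-methoxy-6-[(2-pentyl-1,3-dioxolan-2-yl)methyl]benzoic acid
Conditions: KOH, DMSO–H2O, 90 °C; then cold aq. KHSO4 to pH 4
Reagents that add atoms: potassium hydroxide, [K+].[OH-]
Why: Saponification of the hindered benzoate as in step 12; the water content of the medium should keep the base too weak to isomerise the allyl ether to a propenyl ether.

Step 16
Reactants: 24 4-(allyloxy)-2-methoxy-6-[(2-pentyl-1,3-dioxolan-2-yl)methyl]benzoic acid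
Product: 25 benzyl 4-(allyloxy)-2-methoxy-6-[(2-pentyl-1,3-dioxolan-2-yl)methyl]benzoate
Conditions: BnBr, KHCO3, DMF, rt
Reagents that add atoms: benzyl bromide, BrCc1ccccc1
Why: SN2 alkylation of the carboxylate occurs at the benzylic carbon of BnBr and not at the hindered carbonyl, so the di-ortho-substituted acid should esterify readily under non-acidic conditions.

Step 17
Reactants: 25 benzyl 4-(allyloxy)-2-methoxy-6-[(2-pentyl-1,3-dioxolan-2-yl)methyl]benzoate
Product: 26 benzyl 4-hydroxy-2-methoxy-6-[(2-pentyl-1,3-dioxolan-2-yl)methyl]benzoate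
Conditions: Pd(PPh3)4 (cat.), morpholine, THF, rt
Reagents that add atoms: none
Why: Tsuji–Trost deallylation: zerovalent palladium ionises the aryl allyl ether to a pi-allyl complex and the phenoxide, morpholine captures the allyl group, and the benzyl ester and dioxolane are inert.

Step 18
Reactants: 21 2-(benzyloxy)-4-methoxy-6-[(2-pentyl-1,3-dioxolan-2-yl)methyl]benzoic acid, 26 benzyl 4-hydroxy-2-methoxy-6-[(2-pentyl-1,3-dioxolan-2-yl)methyl]benzoate
Product: 27 4-[(benzyloxy)carbonyl]-3-methoxy-5-[(2-pentyl-1,3-dioxolan-2-yl)methyl]phenyl 2-(benzyloxy)-4-methoxy-6-[(2-pentyl-1,3-dioxolan-2-yl)methyl]benzoate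
Conditions: EDC·HCl, DMAP (1 equiv), CH2Cl2, 0 °C to rt
Reagents that add atoms: none
Why: Steglich esterification under basic conditions that the ketals tolerate; with the ring A 2-OH benzylated and both ketones masked, the only nucleophile is the ring B phenol and the only electrophile the DMAP-activated acyl group.

Step 19
Reactants: 27 the bis-dioxolane depside
Product: 28 4-[(benzyloxy)carbonyl]-3-methoxy-5-(2-oxoheptyl)phenyl 2-(benzyloxy)-4-methoxy-6-(2-oxoheptyl)benzoate
Conditions: 1 M HCl, THF, rt
Reagents that add atoms: water, O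
Why: Acid-catalysed acetal hydrolysis of two dialkyl ketone dioxolanes in dilute aqueous acid, which aryl ester, benzyl ester and benzyl ether should survive; it is placed before the hydrogenolysis so that the free ring B acid never meets acid next to its ketone.

Step 20
Reactants: 28 4-[(benzyloxy)carbonyl]-3-methoxy-5-(2-oxoheptyl)phenyl 2-(benzyloxy)-4-methoxy-6-(2-oxoheptyl)benzoate
Product: 29 4-{[2-hydroxy-4-methoxy-6-(2-oxoheptyl)benzoyl]oxy}-2-methoxy-6-(2-oxoheptyl)benzoic acid (target)
Conditions: H2 (1 atm), Pd/C, EtOAc, rt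
Reagents that add atoms: none
Why: Neutral hydrogenolysis should cleave the benzyl ether of ring A and the benzyl ester of ring B, while the dialkyl ketones and the depside aryl ester are not reduced under these conditions.

**Compound list**
1 | 3,5-bis(benzyloxy)phenol | Oc1cc(OCc2ccccc2)cc(OCc2ccccc2)c1 | starting material
2 | 3,5-bis(benzyloxy)phenyl isopropylcarbamate | CC(C)NC(=O)Oc1cc(OCc2ccccc2)cc(OCc2ccccc2)c1 | intermediate
3 | 3,5-bis(benzyloxy)phenyl (tert-butyldimethylsilyl)(isopropyl)carbamate | CC(C)N(C(=O)Oc1cc(OCc2ccccc2)cc(OCc2ccccc2)c1)[Si](C)(C)C(C)(C)C | intermediate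
4 | {2,4-bis(benzyloxy)-6-[(tert-butyldimethylsilyl)(isopropyl)carbamoyloxy]phenyl}lithium | [Li]c1c(OCc2ccccc2)cc(OCc2ccccc2)cc1OC(=O)N(C(C)C)[Si](C)(C)C(C)(C)C | intermediate
5 | 3,5-bis(benzyloxy)-2-(trimethylsilyl)phenyl (tert-butyldimethylsilyl)(isopropyl)carbamate | CC(C)N(C(=O)Oc1cc(OCc2ccccc2)cc(OCc2ccccc2)c1[Si](C)(C)C)[Si](C)(C)C(C)(C)C | intermediate
6 | 3,5-bis(benzyloxy)-2-(trimethylsilyl)phenyl isopropylcarbamate | CC(C)NC(=O)Oc1cc(OCc2ccccc2)cc(OCc2ccccc2)c1[Si](C)(C)C | intermediate
7 | 3,5-bis(benzyloxy)-2-(trimethylsilyl)phenol | C[Si](C)(C)c1c(O)cc(OCc2ccccc2)cc1OCc1ccccc1 | intermediate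
8 | 3,5-bis(benzyloxy)-2-(trimethylsilyl)phenyl trifluoromethanesulfonate | C[Si](C)(C)c1c(OCc2ccccc2)cc(OCc2ccccc2)cc1OS(=O)(=O)C(F)(F)F | intermediate
9 | dimethyl malonate | COC(=O)CC(=O)OC | starting material
10 | 3,5-bis(benzyloxy)benzyne (1,2-didehydro-3,5-bis(benzyloxy)benzene) | C1#CC(OCc2ccccc2)=CC(OCc2ccccc2)=C1 | intermediate
11 | methyl 2,4-bis(benzyloxy)-6-(2-methoxy-2-oxoethyl)benzoate | COC(=O)Cc1cc(OCc2ccccc2)cc(OCc2ccccc2)c1C(=O)OC | intermediate
12 | 2-[3,5-bis(benzyloxy)-2-(methoxycarbonyl)phenyl]acetic acid | OC(=O)Cc1cc(OCc2ccccc2)cc(OCc2ccccc2)c1C(=O)OC | intermediate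
13 | methyl 2,4-bis(benzyloxy)-6-{2-[methoxy(methyl)amino]-2-oxoethyl}benzoate | CON(C)C(=O)Cc1cc(OCc2ccccc2)cc(OCc2ccccc2)c1C(=O)OC | intermediate
14 | pentylmagnesium bromide | CCCCC[Mg]Br | starting material
15 | methyl 2,4-bis(benzyloxy)-6-{2-[(bromomagnesio)oxy]-2-[methoxy(methyl)amino]heptyl}benzoate (racemic tetrahedral adduct) | CCCCCC(O[Mg]Br)(Cc1cc(OCc2ccccc2)cc(OCc2ccccc2)c1C(=O)OC)N(C)OC | intermediate
16 | methyl 2,4-bis(benzyloxy)-6-(2-oxoheptyl)benzoate | CCCCCC(=O)Cc1cc(OCc2ccccc2)cc(OCc2ccccc2)c1C(=O)OC | intermediate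
17 | methyl 2,4-bis(benzyloxy)-6-[(2-pentyl-1,3-dioxolan-2-yl)methyl]benzoate | CCCCCC1(Cc2cc(OCc3ccccc3)cc(OCc3ccccc3)c2C(=O)OC)OCCO1 | intermediate
18 | methyl 2,4-dihydroxy-6-[(2-pentyl-1,3-dioxolan-2-yl)methyl]benzoate | CCCCCC1(Cc2cc(O)cc(O)c2C(=O)OC)OCCO1 | intermediate
19 | methyl 2-hydroxy-4-methoxy-6-[(2-pentyl-1,3-dioxolan-2-yl)methyl]benzoate | CCCCCC1(Cc2cc(OC)cc(O)c2C(=O)OC)OCCO1 | intermediate
20 | methyl 2-(benzyloxy)-4-methoxy-6-[(2-pentyl-1,3-dioxolan-2-yl)methyl]benzoate | CCCCCC1(Cc2cc(OC)cc(OCc3ccccc3)c2C(=O)OC)OCCO1 | intermediate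
21 | 2-(benzyloxy)-4-methoxy-6-[(2-pentyl-1,3-dioxolan-2-yl)methyl]benzoic acid | CCCCCC1(Cc2cc(OC)cc(OCc3ccccc3)c2C(=O)O)OCCO1 | intermediate
22 | methyl 4-(allyloxy)-2-hydroxy-6-[(2-pentyl-1,3-dioxolan-2-yl)methyl]benzoate | C=CCOc1cc(O)c(C(=O)OC)c(CC2(CCCCC)OCCO2)c1 | intermediate
23 | methyl 4-(allyloxy)-2-methoxy-6-[(2-pentyl-1,3-dioxolan-2-yl)methyl]benzoate | C=CCOc1cc(OC)c(C(=O)OC)c(CC2(CCCCC)OCCO2)c1 | intermediate
24 | 4-(allyloxy)-2-methoxy-6-[(2-pentyl-1,3-dioxolan-2-yl)methyl]benzoic acid | C=CCOc1cc(OC)c(C(=O)O)c(CC2(CCCCC)OCCO2)c1 | intermediate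
25 | benzyl 4-(allyloxy)-2-methoxy-6-[(2-pentyl-1,3-dioxolan-2-yl)methyl]benzoate | C=CCOc1cc(OC)c(C(=O)OCc2ccccc2)c(CC2(CCCCC)OCCO2)c1 | intermediate
26 | benzyl 4-hydroxy-2-methoxy-6-[(2-pentyl-1,3-dioxolan-2-yl)methyl]benzoate | Oc1cc(OC)c(C(=O)OCc2ccccc2)c(CC2(CCCCC)OCCO2)c1 | intermediate
27 | 4-[(benzyloxy)carbonyl]-3-methoxy-5-[(2-pentyl-1,3-dioxolan-2-yl)methyl]phenyl 2-(benzyloxy)-4-methoxy-6-[(2-pentyl-1,3-dioxolan-2-yl)methyl]benzoate | CCCCCC1(Cc2cc(OC)cc(OCc3ccccc3)c2C(=O)Oc2cc(OC)c(C(=O)OCc3ccccc3)c(CC3(CCCCC)OCCO3)c2)OCCO1 | intermediate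
28 | 4-[(benzyloxy)carbonyl]-3-methoxy-5-(2-oxoheptyl)phenyl 2-(benzyloxy)-4-methoxy-6-(2-oxoheptyl)benzoate | CCCCCC(=O)Cc1cc(OC)cc(OCc2ccccc2)c1C(=O)Oc1cc(CC(=O)CCCCC)c(C(=O)OCc2ccccc2)c(OC)c1 | intermediate
29 | 4-{[2-hydroxy-4-methoxy-6-(2-oxoheptyl)benzoyl]oxy}-2-methoxy-6-(2-oxoheptyl)benzoic acid | CCCCCC(=O)Cc1cc(OC)cc(O)c1C(=O)Oc1cc(CC(=O)CCCCC)c(C(=O)O)c(OC)c1 | target

**Step count and risks**

Total step count: 20. Longest linear sequence: 17 steps (steps 1–9, 13–17, 18–20); the ring A branch (steps 10–12) joins at step 18.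

Steps most likely to fail:

1. Step 4 (aryne insertion). The aryl anion may be protonated before the acyl group migrates, leaving plain arylation of the malonate; the product may be arylated a second time by the aryne; or the nucleophile may add at the wrong aryne terminus. Fallback, setting out from phenol 1 and returning at 11 without an aryne: triflation of 1 (Tf2O, pyridine, CH2Cl2) should give 3,5-bis(benzyloxy)phenyl trifluoromethanesulfonate F1. Palladium-catalysed alpha-arylation of dimethyl malonate 9 (Pd(OAc)2, a bulky di-tert-butylbiarylphosphine, K3PO4, toluene, 100 °C) should give dimethyl 2-[3,5-bis(benzyloxy)phenyl]malonate F2. Krapcho demethoxycarbonylation (NaCl, wet DMSO, 150 °C) should give methyl 2-[3,5-bis(benzyloxy)phenyl]acetate F3. Vilsmeier–Haack formylation (POCl3, DMF) is expected at C2, para to one benzyloxy group and ortho to the other, since C4 between the two ethers is the more hindered site; this gives methyl 2-[3,5-bis(benzyloxy)-2-formylphenyl]acetate F4. Pinnick oxidation (NaClO2, NaH2PO4, 2-methyl-2-butene, t-BuOH–H2O) should give 2,4-bis(benzyloxy)-6-(2-methoxy-2-oxoethyl)benzoic acid F5, and methylation of the carboxylate (MeI, K2CO3, DMF) returns to the route at 11.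

2. Step 18 (depside esterification). Attack of the phenol on the di-ortho-substituted acyl donor may be so slow that the carbodiimide adduct rearranges by O-to-N acyl shift to an unreactive N-acylurea. Fallback, setting out from acid 21 and returning at 27: in place of in situ activation, 21 would be converted under neutral conditions with 1-chloro-N,N,2-trimethylprop-1-en-1-amine (CH2Cl2, 0 °C) into the preformed, far more electrophilic 2-(benzyloxy)-4-methoxy-6-[(2-pentyl-1,3-dioxolan-2-yl)methyl]benzoyl chloride F6. This is added to phenol 26 with Et3N and DMAP in CH2Cl2 at 0 °C to give 27.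

3. Step 2 (ortho-silylation). Deprotonation at a benzylic OCH2 position with subsequent Wittig rearrangement, or metalation at C4 between the two ethers, may compete with lithiation next to the carbamate. Fallback, setting out from phenol 1 and returning at 8 without a carbamate: monobromination ortho to the hydroxyl group (NBS, CH2Cl2, −78 °C) should give 3,5-bis(benzyloxy)-2-bromophenol F7, to be separated from any 4-bromo isomer. O-Silylation with hexamethyldisilazane (THF, 65 °C) should give [3,5-bis(benzyloxy)-2-bromophenoxy]trimethylsilane F8. Bromine–lithium exchange (n-BuLi, THF, −78 °C) triggers a retro-Brook oxygen-to-carbon silyl shift to lithium 3,5-bis(benzyloxy)-2-(trimethylsilyl)phenolate F9, which is triflated in the same flask with Tf2O to give 8.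

**Further compounds**
F1 | step 4 | 3,5-bis(benzyloxy)phenyl trifluoromethanesulfonate | O=S(=O)(Oc1cc(OCc2ccccc2)cc(OCc2ccccc2)c1)C(F)(F)F
F2 | step 4 | dimethyl 2-[3,5-bis(benzyloxy)phenyl]malonate | COC(=O)C(C(=O)OC)c1cc(OCc2ccccc2)cc(OCc2ccccc2)c1
F3 | step 4 | methyl 2-[3,5-bis(benzyloxy)phenyl]acetate | COC(=O)Cc1cc(OCc2ccccc2)cc(OCc2ccccc2)c1
F4 | step 4 | methyl 2-[3,5-bis(benzyloxy)-2-formylphenyl]acetate | COC(=O)Cc1cc(OCc2ccccc2)cc(OCc2ccccc2)c1C=O
F5 | step 4 | 2,4-bis(benzyloxy)-6-(2-methoxy-2-oxoethyl)benzoic acid | COC(=O)Cc1cc(OCc2ccccc2)cc(OCc2ccccc2)c1C(=O)O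
F6 | step 18 | 2-(benzyloxy)-4-methoxy-6-[(2-pentyl-1,3-dioxolan-2-yl)methyl]benzoyl chloride | CCCCCC1(Cc2cc(OC)cc(OCc3ccccc3)c2C(=O)Cl)OCCO1
F7 | step 2 | 3,5-bis(benzyloxy)-2-bromophenol | Oc1cc(OCc2ccccc2)cc(OCc2ccccc2)c1Br
F8 | step 2 | [3,5-bis(benzyloxy)-2-bromophenoxy]trimethylsilane | C[Si](C)(C)Oc1cc(OCc2ccccc2)cc(OCc2ccccc2)c1Br
F9 | step 2 | lithium 3,5-bis(benzyloxy)-2-(trimethylsilyl)phenolate | [Li+].[O-]c1cc(OCc2ccccc2)cc(OCc2ccccc2)c1[Si](C)(C)C
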